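**Retrosynthetic overview**

- The target comes from its naphthol silyl ether by fluoride desilylation; the silyl ether comes from a 4-aryl-1,2-dihydronaphthalen-1-ol by hydroxyl-directed hydrogenation of C3=C4, which returns hydrogen to C4 from the face of the C1 hydroxyl and gives the 1,4-trans product.
- The dihydronaphthalenol comes from an enantiopure 2-(1-arylallyl)-3-methoxybenzaldehyde by an intramolecular carbonyl-ene cyclisation that forms C1–C2 and moves the C4 hydrogen to the aldehyde oxygen. This closes the saturated ring, the only ring made in the route; both arenes are bought.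
- The aldehyde comes from an aryl bromide (Br to CHO) after O-silylation; the diarylmethine centre is set by catalytic asymmetric vinyl transfer from a vinylboronate to an o-quinone methide, itself derived from the ortho-hydroxyalkylation product of 8-methoxy-1-naphthol and 2-bromo-6-methoxybenzaldehyde.
- Structural feature exploited: the saturated ring of the tetralin (C1 carbinol, C2, C3, C4 diarylmethine, C4a, C8a) holds the doubly benzylic C4–H and the C1–O bond in a 1,4-relationship on the adjacent arene carbons C4a and C8a, so a six-atom ene array C1–O···H–C4–C3=C2 can be drawn across that ring.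

Key step: step 6

Assumption: (R)-3,3'-dibromo-1,1'-bi-2-naphthol is taken as the catalyst enantiomer that gives the (R)-diarylmethine in step 3; if the sense proves opposite, the (S)-catalyst is used and nothing else changes.

**Step 1**
Reactants: 1 8-methoxynaphthalen-1-ol; 2 2-bromo-6-methoxybenzaldehyde
Product: 4 rac-2-[(2-bromo-6-methoxyphenyl)(hydroxy)methyl]-8-methoxynaphthalen-1-ol, via bromomagnesium 8-methoxynaphthalen-1-olate 3 (not isolated)
Conditions: EtMgBr (1.0 equiv), Et2O, 0 °C; solvent exchange to CH2Cl2; 2, rt; aq. NH4Cl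
Reagents that add atoms: none
Why: Deprotonation gives magnesium naphthoxide 3, whose metal binds the aldehyde and delivers it to the ortho carbon C2 through a six-membered chelate (magnesium-templated ortho-hydroxyalkylation of a phenoxide, an aldol-type Friedel–Crafts reaction), so only the 2-substituted naphthol should form, and no stereocontrol is needed because this carbinol centre is erased in step 3.

**Step 2**
Reactants: 4 rac-2-[(2-bromo-6-methoxyphenyl)(hydroxy)methyl]-8-methoxynaphthalen-1-ol
Product: 5 rac-2-[(2-bromo-6-methoxyphenyl)(ethoxy)methyl]-8-methoxynaphthalen-1-ol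
Conditions: EtOH, pyridinium p-toluenesulfonate (5 mol %), 3 Å MS, rt
Reagents that add atoms: ethanol, CCO
Why: Acid-catalysed SN1 etherification exchanges only the doubly activated benzylic hydroxyl for ethoxy, giving a precursor that cannot tie up the boron reagent of step 3 as a cyclic boronate and that loses ethanol on warming.

**Step 3**
Reactants: 5 rac-2-[(2-bromo-6-methoxyphenyl)(ethoxy)methyl]-8-methoxynaphthalen-1-ol; 6 dibutyl vinylboronate
Product: 8 (R)-2-[1-(2-bromo-6-methoxyphenyl)prop-2-en-1-yl]-8-methoxynaphthalen-1-ol, via quinone methide 7 (not isolated)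
Conditions: 6 (2 equiv), (R)-3,3'-dibromo-1,1'-bi-2-naphthol (15 mol %), PhMe, 4 Å MS, 60 °C; aqueous work-up
Reagents that add atoms: none
Why: Heating releases ethanol from 5 to give quinone methide 7, while the acyclic ester 6 (unlike a pinacol ester) exchanges an alkoxy group for the chiral diol; the resulting boronate binds the quinone methide oxygen and passes its vinyl group to the exocyclic carbon through a closed six-membered transition state (biphenol-catalysed asymmetric conjugate addition of an alkenylboronate to an o-quinone methide), the diol fixing the face attacked and hence the (R) centre that becomes C4.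

**Step 4**
Reactants: 8 (R)-2-[1-(2-bromo-6-methoxyphenyl)prop-2-en-1-yl]-8-methoxynaphthalen-1-ol
Product: 9 (R)-tert-butyl({2-[1-(2-bromo-6-methoxyphenyl)prop-2-en-1-yl]-8-methoxynaphthalen-1-yl}oxy)dimethylsilane
Conditions: TBSOTf, 2,6-lutidine, CH2Cl2, 0 °C to rt
Reagents that add atoms: tert-butyldimethylsilyl trifluoromethanesulfonate (TBSOTf), CC(C)(C)[Si](C)(C)OS(=O)(=O)C(F)(F)F
Why: O-Silylation with the silyl triflate is chosen because the naphthol is hindered and hydrogen-bonded to the peri methoxy group; the silyl ether masks the acidic OH against t-BuLi and Me2AlCl and leaves the C1 hydroxyl as the only directing group in step 7.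

**Step 5**
Reactants: 9 (R)-tert-butyl({2-[1-(2-bromo-6-methoxyphenyl)prop-2-en-1-yl]-8-methoxynaphthalen-1-yl}oxy)dimethylsilane
Product: 11 (R)-2-{1-[1-(tert-butyldimethylsilyloxy)-8-methoxynaphthalen-2-yl]prop-2-en-1-yl}-3-methoxybenzaldehyde, via aryllithium 10 (not isolated)
Conditions: t-BuLi (2.1 equiv), Et2O, −78 °C; DMF, −78 to 0 °C; aq. NH4Cl
Reagents that add atoms: N,N-dimethylformamide (DMF), CN(C)C=O
Why: Bromine–lithium exchange at −78 °C is much faster than deprotonation of the doubly benzylic C–H, so aryllithium 10 should form with the stereocentre intact and be formylated by DMF (Bouveault-type aldehyde synthesis); a 2-allylphenyllithium of this kind has no favourable carbolithiation path.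

**Step 6**
Reactants: 11 (R)-2-{1-[1-(tert-butyldimethylsilyloxy)-8-methoxynaphthalen-2-yl]prop-2-en-1-yl}-3-methoxybenzaldehyde
Product: 13 (S)-4-[1-(tert-butyldimethylsilyloxy)-8-methoxynaphthalen-2-yl]-5-methoxy-1,2-dihydronaphthalen-1-ol, via chloro(methyl)aluminium alkoxide 12 (not isolated)
Conditions: Me2AlCl (2.0 equiv), CH2Cl2 (0.02 M), −78 to −20 °C; aq. NaHCO3, then aq. potassium sodium tartrate
Reagents that add atoms: none
Why: Proposed new method: Me2AlCl on the aldehyde oxygen makes C1 electrophilic enough for the terminal vinyl carbon C2 to bond to it while the C4–H bond, aligned with the alkene π system and weakened by two aryl groups, gives its hydrogen to the carbonyl oxygen in the same event, so that C1, O, H, C4, C3 and C2 form the ene array and aluminium alkoxide 12 results after loss of methane. The closest known reaction type is the Me2AlCl-promoted intramolecular carbonyl-ene cyclisation of alkenyl aldehydes, in which the hydrogen normally comes from an allylic position outside the ring being made, whereas here it bridges that ring. The saturated ring closes 6-exo-trig at the aldehyde carbon with both alkene carbons inside the ring, through a boat in which C1 and C4 act as bridgeheads joined by the C2–C3 unit, by the migrating O···H pair and by the arene bond C4a–C8a. The C1 stereocentre is set by the C4 stereocentre of 11, because only an oxygen on the ring face from which the C4 hydrogen departs can receive it, which turns (R)-C4 into (S)-C1 before C4 becomes planar. The step needs this concerted path to win over a stepwise cationic closure and over methyl transfer from aluminium; the substrate helps because the vinyl group has no other allylic hydrogen, the aldehyde cannot enolise, a free secondary cation at C3 is unfavourable without participation of the C4–H bond, and the new C3=C4 bond is conjugated with two arenes.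

**Step 7**
Reactants: 13 (S)-4-[1-(tert-butyldimethylsilyloxy)-8-methoxynaphthalen-2-yl]-5-methoxy-1,2-dihydronaphthalen-1-ol
Product: 14 (1S,4R)-4-[1-(tert-butyldimethylsilyloxy)-8-methoxynaphthalen-2-yl]-5-methoxy-1,2,3,4-tetrahydronaphthalen-1-ol
Conditions: [Ir(cod)(PCy3)(py)]PF6 (10 mol %), H2 (1 atm), CH2Cl2, 0 °C to rt; 13 used directly, without contact with acid
Reagents that add atoms: none
Why: Hydroxyl-directed homogeneous hydrogenation: the C1 hydroxyl binds the cationic iridium centre, which adds H2 to the homoallylic C3=C4 bond from the hydroxyl face, so the new C4 hydrogen is cis to OH and the naphthyl group trans, i.e. (4R); the silyl ether keeps the naphthol oxygen from competing as a director, and any slow rotation about the C4–naphthyl bond in 13 ends once C4 is saturated.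

**Step 8**
Reactants: 14 (1S,4R)-4-[1-(tert-butyldimethylsilyloxy)-8-methoxynaphthalen-2-yl]-5-methoxy-1,2,3,4-tetrahydronaphthalen-1-ol
Product: 15 (1S,4R)-4-(1-hydroxy-8-methoxynaphthalen-2-yl)-5-methoxy-1,2,3,4-tetrahydronaphthalen-1-ol
Conditions: Bu4NF (1.2 equiv), THF, 0 °C, argon; aq. NH4Cl
Reagents that add atoms: none
Why: Fluoride-induced cleavage of the aryl silyl ether (Si–F bond formation) frees the naphthol without touching the secondary benzylic alcohol or either stereocentre.

**Compound list**

1 | 8-methoxynaphthalen-1-ol | COc1cccc2cccc(O)c12 | starting material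
2 | 2-bromo-6-methoxybenzaldehyde | COc1cccc(Br)c1C=O | starting material
3 | bromomagnesium 8-methoxynaphthalen-1-olate | COc1cccc2cccc(O[Mg]Br)c12 | intermediate (not isolated)
4 | rac-2-[(2-bromo-6-methoxyphenyl)(hydroxy)methyl]-8-methoxynaphthalen-1-ol | COc1cccc(Br)c1C(O)c1ccc2cccc(OC)c2c1O | intermediate
5 | rac-2-[(2-bromo-6-methoxyphenyl)(ethoxy)methyl]-8-methoxynaphthalen-1-ol | CCOC(c1c(Br)cccc1OC)c1ccc2cccc(OC)c2c1O | intermediate
6 | dibutyl vinylboronate (dibutyl ethenylboronate) | C=CB(OCCCC)OCCCC | starting material
7 | (E)-2-[(2-bromo-6-methoxyphenyl)methylidene]-8-methoxynaphthalen-1(2H)-one (E geometry expected) | COc1cccc(Br)c1/C=C1\C=Cc2cccc(OC)c2C1=O | intermediate (not isolated)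
8 | (R)-2-[1-(2-bromo-6-methoxyphenyl)prop-2-en-1-yl]-8-methoxynaphthalen-1-ol | COc1cccc(Br)c1[C@H](C=C)c1ccc2cccc(OC)c2c1O | intermediate
9 | (R)-tert-butyl({2-[1-(2-bromo-6-methoxyphenyl)prop-2-en-1-yl]-8-methoxynaphthalen-1-yl}oxy)dimethylsilane | COc1cccc(Br)c1[C@H](C=C)c1ccc2cccc(OC)c2c1O[Si](C)(C)C(C)(C)C | intermediate
10 | (R)-{2-[1-(1-(tert-butyldimethylsilyloxy)-8-methoxynaphthalen-2-yl)prop-2-en-1-yl]-3-methoxyphenyl}lithium | COc1cccc([Li])c1[C@H](C=C)c1ccc2cccc(OC)c2c1O[Si](C)(C)C(C)(C)C | intermediate (not isolated)
11 | (R)-2-{1-[1-(tert-butyldimethylsilyloxy)-8-methoxynaphthalen-2-yl]prop-2-en-1-yl}-3-methoxybenzaldehyde | COc1cccc(C=O)c1[C@H](C=C)c1ccc2cccc(OC)c2c1O[Si](C)(C)C(C)(C)C | intermediate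
12 | chloro(methyl)aluminium (S)-4-[1-(tert-butyldimethylsilyloxy)-8-methoxynaphthalen-2-yl]-5-methoxy-1,2-dihydronaphthalen-1-olate | COc1cccc2c1C(c1ccc3cccc(OC)c3c1O[Si](C)(C)C(C)(C)C)=CC[C@@H]2O[Al](C)Cl | intermediate (not isolated)
13 | (S)-4-[1-(tert-butyldimethylsilyloxy)-8-methoxynaphthalen-2-yl]-5-methoxy-1,2-dihydronaphthalen-1-ol | COc1cccc2c1C(c1ccc3cccc(OC)c3c1O[Si](C)(C)C(C)(C)C)=CC[C@@H]2O | intermediate
14 | (1S,4R)-4-[1-(tert-butyldimethylsilyloxy)-8-methoxynaphthalen-2-yl]-5-methoxy-1,2,3,4-tetrahydronaphthalen-1-ol | COc1cccc2c1[C@@H](c1ccc3cccc(OC)c3c1O[Si](C)(C)C(C)(C)C)CC[C@@H]2O | intermediate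
15 | (1S,4R)-4-(1-hydroxy-8-methoxynaphthalen-2-yl)-5-methoxy-1,2,3,4-tetrahydronaphthalen-1-ol | COc1cccc2c1[C@@H](c1ccc3cccc(OC)c3c1O)CC[C@@H]2O | target

**Total step count:** 8. **Longest linear sequence:** 8 steps (from 1 or 2 to 15).

**Steps most likely to fail**

1. Step 6 (new method). The bridged ene array may be too strained: the migrating hydrogen must span C4 and the oxygen on C1 at an acute C–H–O angle, and the naphthyl group has to swing into the plane of the benzaldehyde ring next to its methoxy group. The ring could then close by a stepwise cationic path (C1–C2 bonding with a hydride shift from C4 to C3 and later proton loss), which removes the facial lock between oxygen and hydrogen and erodes enantiomeric purity at C1. Methyl transfer from aluminium to the aldehyde, and ionisation of the new benzylic alkoxide with loss of water to a naphthalene, are further losses.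
 Fallback (known chemistry, no ene step and no C3=C4 alkene), setting out from bromide 9 and rejoining at 14: linear-selective hydroformylation of the vinyl group (Rh(acac)(CO)2, Xantphos, CO/H2 1:1, 10 bar, PhMe, 70 °C) should give (R)-4-(2-bromo-6-methoxyphenyl)-4-[1-(tert-butyldimethylsilyloxy)-8-methoxynaphthalen-2-yl]butanal F1. Pinnick oxidation (NaClO2, NaH2PO4, 2-methylbut-2-ene, t-BuOH/H2O) should give the corresponding butanoic acid F2. Coupling with MeNHOMe·HCl (EDC·HCl, i-Pr2NEt, CH2Cl2) should give the N-methoxy-N-methylbutanamide F3. Parham cyclisation (t-BuLi, THF, −78 °C; bromine–lithium exchange, then attack on the amide) should close the ring to (R)-4-[1-(tert-butyldimethylsilyloxy)-8-methoxynaphthalen-2-yl]-5-methoxy-3,4-dihydronaphthalen-1(2H)-one F4, with C4 never becoming planar. Corey–Bakshi–Shibata reduction ((R)-2-methyl-CBS-oxazaborolidine, BH3·SMe2, THF, −20 °C) should then set (1S) under reagent control and deliver 14, from which step 8 follows.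

2. Step 7. The hindered trisubstituted alkene, flanked by the peri methoxy group and the ortho-substituted naphthyl ring, may bind iridium poorly through the hydroxyl, giving slow reduction or poor facial selectivity. The acidic iridium hydride may also promote loss of water from the benzylic homoallylic alcohol, aromatising the ring to a 1-arylnaphthalene.
 Fallback, setting out from 13 and rejoining at 15: silylation of the C1 hydroxyl (Et3SiCl, imidazole, CH2Cl2) should give (S)-tert-butyl{[8-methoxy-2-(8-methoxy-4-triethylsilyloxy-3,4-dihydronaphthalen-1-yl)naphthalen-1-yl]oxy}dimethylsilane F6, which can no longer ionise easily or direct. Catalyst-controlled asymmetric hydrogenation of this 1-aryl-3,4-dihydronaphthalene with [Ir(cod)(tBu-PHOX)][B(3,5-(CF3)2C6H3)4] (tBu-PHOX = 4-tert-butyl-2-[2-(diphenylphosphino)phenyl]-4,5-dihydrooxazole; the ligand enantiomer is chosen as the one matched with the C1 centre; H2 50 bar, CH2Cl2) should give the (1S,4R)-bis-silyl ether F7. Excess Bu4NF in THF removes both silyl groups to give 15.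

3. Step 3. Transfer of an unsubstituted vinyl group from boron may be slow, so that uncatalysed (racemic) addition or dimerisation of the quinone methide competes, and the twisted 2,6-disubstituted aryl group may lower facial discrimination by the diol.
 Fallback, setting out from 5 and rejoining at 8: treatment of 5 with CH2=CHMgBr (3 equiv, THF, 0 °C to rt) deprotonates the naphthol, expels ethoxide and adds vinyl to the quinone methide formed in the flask (7), giving racemic 2-[1-(2-bromo-6-methoxyphenyl)prop-2-en-1-yl]-8-methoxynaphthalen-1-ol F5. Resolution by preparative chromatography on a chiral stationary phase then supplies the (R)-enantiomer 8.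

**Further compounds**

F1 | step 6 | (R)-4-(2-bromo-6-methoxyphenyl)-4-[1-(tert-butyldimethylsilyloxy)-8-methoxynaphthalen-2-yl]butanal | COc1cccc(Br)c1[C@H](CCC=O)c1ccc2cccc(OC)c2c1O[Si](C)(C)C(C)(C)C
F2 | step 6 | (R)-4-(2-bromo-6-methoxyphenyl)-4-[1-(tert-butyldimethylsilyloxy)-8-methoxynaphthalen-2-yl]butanoic acid | COc1cccc(Br)c1[C@H](CCC(=O)O)c1ccc2cccc(OC)c2c1O[Si](C)(C)C(C)(C)C
F3 | step 6 | (R)-4-(2-bromo-6-methoxyphenyl)-4-[1-(tert-butyldimethylsilyloxy)-8-methoxynaphthalen-2-yl]-N-methoxy-N-methylbutanamide | COc1cccc(Br)c1[C@H](CCC(=O)N(C)OC)c1ccc2cccc(OC)c2c1O[Si](C)(C)C(C)(C)C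
F4 | step 6 | (R)-4-[1-(tert-butyldimethylsilyloxy)-8-methoxynaphthalen-2-yl]-5-methoxy-3,4-dihydronaphthalen-1(2H)-one | COc1cccc2c1[C@@H](c1ccc3cccc(OC)c3c1O[Si](C)(C)C(C)(C)C)CCC2=O
F5 | step 3 | rac-2-[1-(2-bromo-6-methoxyphenyl)prop-2-en-1-yl]-8-methoxynaphthalen-1-ol | COc1cccc(Br)c1C(C=C)c1ccc2cccc(OC)c2c1O
F6 | step 7 | (S)-tert-butyl{[8-methoxy-2-(8-methoxy-4-triethylsilyloxy-3,4-dihydronaphthalen-1-yl)naphthalen-1-yl]oxy}dimethylsilane | COc1cccc2c1C(c1ccc3cccc(OC)c3c1O[Si](C)(C)C(C)(C)C)=CC[C@@H]2O[Si](CC)(CC)CC
F7 | step 7 | tert-butyl{[8-methoxy-2-((1R,4S)-8-methoxy-4-triethylsilyloxy-1,2,3,4-tetrahydronaphthalen-1-yl)naphthalen-1-yl]oxy}dimethylsilane | COc1cccc2c1[C@@H](c1ccc3cccc(OC)c3c1O[Si](C)(C)C(C)(C)C)CC[C@@H]2O[Si](CC)(CC)CC
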